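**Retrosynthetic overview** (locants on the bicycle follow octahydronaphthalene numbering; C1 carries the trienoic acid chain)
1. Target ⇐ one fluoride step that frees the acid and the primary alcohol; the exocyclic E-enone at C2 ⇐ C2 ketone by alkynyl addition and Meyer–Schuster rearrangement.
2. (2E,4Z,6E)-Trienoate chain ⇐ C1 propynyl group by hydrozirconation/Negishi coupling with a (2E,4Z)-5-iodo-4-methylpentadienoate, whose Z geometry comes from copper-catalysed carbomagnesiation of propargyl alcohol.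
3. cis-Octalin ⇐ intramolecular Diels–Alder reaction of an acyclic (E)-enoate carrying a (1E,3E)-1-silyloxy-2-methyl diene; ring A and ring B close together in this single step, and no other ring is formed.
4. Acyclic triene ⇐ (R)-Roche ester (C8), Keck crotylation (C7, C6), Wittig olefination and B-alkyl Suzuki coupling with (E)-3-iodo-2-methylacrolein.

Assumption: the SMILES is read as the (1R,4aS,6S,7R,8R,8aR) enantiomer with a cis ring fusion, and commercial crotyltributylstannane (E/Z mixture, E drawn) is used because the BF3-promoted addition is stereoconvergent.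

**Step 1**
Reactants: 1 prop-2-yn-1-ol
Product: 3 (E)-3-iodo-2-methylprop-2-en-1-ol, via alkenylalane 2 (not isolated)
Conditions: AlMe3 (3 equiv), Cp2ZrCl2 (0.25 equiv), CH2Cl2, 0 °C to rt; then I2, THF, −30 °C to 0 °C; aq. K2CO3
Reagents that add atoms: trimethylaluminium, C[Al](C)C; iodine, [I][I]
Why: Negishi zirconium-catalysed carboalumination adds methyl and aluminium syn across the alkyne (methyl on the inner carbon), and iodinolysis of the C–Al bond with retention gives the E iodoalkene.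

**Step 2**
Reactants: 3 (E)-3-iodo-2-methylprop-2-en-1-ol
Product: 4 (E)-3-iodo-2-methylprop-2-enal
Conditions: MnO2 (15 equiv), CH2Cl2, rt
Reagents that add atoms: none
Why: MnO2 oxidation of an allylic alcohol, which leaves the alkene geometry untouched.

**Step 3**
Reactants: 1 prop-2-yn-1-ol
Product: 6 (Z)-3-iodo-2-methylprop-2-en-1-ol, via alkenylmagnesium chelate 5 (not isolated)
Conditions: MeMgBr (2.5 equiv), CuI (0.1 equiv), THF, −10 °C to rt; then I2, −40 °C to 0 °C; aq. NH4Cl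
Reagents that add atoms: methylmagnesium bromide, C[Mg]Br; iodine, [I][I]
Why: copper-catalysed anti carbomagnesiation of the magnesium propargyl alkoxide (Duboudin–Jousseaume) holds magnesium cis to the CH2O group in a chelate, so iodinolysis gives the Z iodoalkene.

**Step 4**
Reactants: 6 (Z)-3-iodo-2-methylprop-2-en-1-ol
Product: 7 (Z)-3-iodo-2-methylprop-2-enal
Conditions: MnO2 (15 equiv), CH2Cl2, 0 °C to rt, used at once
Reagents that add atoms: none
Why: MnO2 allylic oxidation under neutral conditions keeps the Z iodoalkene intact.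

**Step 5**
Reactants: 7 (Z)-3-iodo-2-methylprop-2-enal; 8 2-(trimethylsilyl)ethanol; 9 (triphenylphosphoranylidene)ketene
Product: 11 2-(trimethylsilyl)ethyl (2E,4Z)-5-iodo-4-methylpenta-2,4-dienoate, via ester ylide 10 (not isolated)
Conditions: 8, 9, toluene, 80 °C; then 7, rt
Reagents that add atoms: none
Why: the alcohol adds to the ketenylidene ylide to give a stabilised ester ylide, whose Wittig reaction with the enal is E-selective and does not touch the Z iodoalkene.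

**Step 6**
Reactants: 12 methyl (R)-3-hydroxy-2-methylpropanoate
Product: 13 methyl (R)-3-[(tert-butyldimethylsilyl)oxy]-2-methylpropanoate
Conditions: TBSCl, imidazole, CH2Cl2, rt
Reagents that add atoms: tert-butyldimethylsilyl chloride, CC(C)(C)[Si](C)(C)Cl
Why: standard silylation of the primary alcohol; the purchased stereocentre (future C8) is not involved.

**Step 7**
Reactants: 13 methyl (R)-3-[(tert-butyldimethylsilyl)oxy]-2-methylpropanoate
Product: 14 (R)-3-[(tert-butyldimethylsilyl)oxy]-2-methylpropanal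
Conditions: i-Bu2AlH (1.1 equiv), CH2Cl2, −78 °C; aq. potassium sodium tartrate
Reagents that add atoms: none
Why: partial reduction of the ester stops at the aldehyde because the aluminium hemiacetal is stable at −78 °C, and the α-stereocentre does not epimerise under these conditions.

**Step 8**
Reactants: 14 (R)-3-[(tert-butyldimethylsilyl)oxy]-2-methylpropanal; 15 (E)-but-2-en-1-yl(tributyl)stannane
Product: 17 (2R,3R,4S)-2,4-dimethylhex-5-ene-1,3-diol, via silylated homoallylic alcohol 16 (not isolated)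
Conditions: 15 (1.5 equiv), BF3·OEt2 (1.2 equiv), CH2Cl2, −78 °C; then HCl (1% in MeOH), 0 °C to rt
Reagents that add atoms: none
Why: Keck crotylstannane addition through an open transition state gives the 3,4-syn relationship whatever the crotyl geometry, Felkin–Anh control by the non-chelating β-silyloxy aldehyde sets C3 syn to the C2 methyl (all-syn triad), and the methanolic HCl quench removes the primary silyl ether in the same flask.

**Step 9**
Reactants: 17 (2R,3R,4S)-2,4-dimethylhex-5-ene-1,3-diol; 18 methyl (triphenylphosphoranylidene)acetate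
Product: 20 methyl (2E,4R,5R,6S)-5-hydroxy-4,6-dimethylocta-2,7-dienoate, via hydroxy aldehyde 19 (not isolated)
Conditions: TEMPO (0.1 equiv), PhI(OAc)2 (1.1 equiv), CH2Cl2, rt; then 18 (1.5 equiv), rt
Reagents that add atoms: none
Why: TEMPO/PhI(OAc)2 oxidises only the primary alcohol, and the stabilised ylide traps the sensitive β-hydroxy aldehyde in a one-pot E-selective Wittig olefination without epimerisation.

**Step 10**
Reactants: 20 methyl (2E,4R,5R,6S)-5-hydroxy-4,6-dimethylocta-2,7-dienoate; 4 (E)-3-iodo-2-methylprop-2-enal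
Product: 22 methyl (2E,4R,5R,6S,9E)-5-hydroxy-4,6,10-trimethyl-11-oxoundeca-2,9-dienoate, via B-alkyl-9-BBN borane 21 (not isolated)
Conditions: 9-BBN-H (2.5 equiv), THF, 0 °C to rt; then 4, PdCl2(dppf) (5 mol %), AsPh3, Cs2CO3, DMF–H2O, rt
Reagents that add atoms: none
Why: 9-BBN hydroborates only the terminal alkene (anti-Markovnikov), and the B-alkyl Suzuki–Miyaura coupling joins the alkylborane to the iodoalkene with retention of the E geometry.

**Step 11**
Reactants: 22 methyl (2E,4R,5R,6S,9E)-5-hydroxy-4,6,10-trimethyl-11-oxoundeca-2,9-dienoate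
Product: 23 methyl (2E,4R,5R,6S,8E,10E)-5,11-bis[(tert-butyldimethylsilyl)oxy]-4,6,10-trimethylundeca-2,8,10-trienoate
Conditions: TBSOTf (2.5 equiv), Et3N (4 equiv), CH2Cl2, −78 °C to 0 °C
Reagents that add atoms: tert-butyldimethylsilyl trifluoromethanesulfonate, CC(C)(C)[Si](C)(C)OS(=O)(=O)C(F)(F)F
Why: the alcohol is silylated and the enal undergoes soft γ-enolisation to the silyl dienol ether, the s-trans enal giving the 10E enol ether and allylic strain with the C10 methyl giving the new 8E alkene.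

**Step 12**
Reactants: 23 methyl (2E,4R,5R,6S,8E,10E)-5,11-bis[(tert-butyldimethylsilyl)oxy]-4,6,10-trimethylundeca-2,8,10-trienoate
Product: 24 methyl (1S,2R,4aS,6S,7R,8R,8aS)-2,7-bis[(tert-butyldimethylsilyl)oxy]-3,6,8-trimethyl-1,2,4a,5,6,7,8,8a-octahydronaphthalene-1-carboxylate
Conditions: toluene (0.01 M), BHT (cat.), 130 °C, sealed tube
Reagents that add atoms: none
Why: intramolecular Diels–Alder reaction through a chair-like tether with the C6 methyl, C7 silyloxy and C8 methyl groups equatorial and the ester exo (tether endo, the endo-ester mode being penalised by the clash with the diene methyl), which closes ring A and ring B at once, gives the cis fusion at C4a/C8a, puts the ester at C1 cis to H8a (from the E enoate) and sets C2 trans to the ester.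

**Step 13**
Reactants: 24 octalin methyl ester
Product: 25 (1S,2R,4aS,6S,7R,8R,8aS)-2,7-bis[(tert-butyldimethylsilyl)oxy]-3,6,8-trimethyl-1,2,4a,5,6,7,8,8a-octahydronaphthalene-1-carbaldehyde
Conditions: i-Bu2AlH (1.2 equiv), CH2Cl2, −78 °C; aq. potassium sodium tartrate
Reagents that add atoms: none
Why: partial reduction of the hindered β-silyloxy ester stops at the aldehyde at −78 °C and does not touch C1.

**Step 14**
Reactants: 25 octalin carbaldehyde
Product: 28 (1R,2R,4aS,6S,7R,8R,8aS)-2,7-bis[(tert-butyldimethylsilyl)oxy]-3,6,8-trimethyl-1-(prop-1-yn-1-yl)-1,2,4a,5,6,7,8,8a-octahydronaphthalene, via terminal alkyne 26 (not isolated), via lithium acetylide 27 (not isolated)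
Conditions: TMSCHN2, n-BuLi, THF, −78 °C, then 25, −78 °C to rt; n-BuLi, −78 °C; MeI, −78 °C to rt
Reagents that add atoms: (trimethylsilyl)diazomethane, C[Si](C)(C)C=[N+]=[N-]; iodomethane, CI
Why: Colvin rearrangement (addition of the lithiated diazomethane, Peterson elimination, loss of N2 and 1,2-hydride shift of the alkylidene carbene) gives the alkyne without epimerising C1, and the acetylide is methylated in the same flask.

**Step 15**
Reactants: 28 propynyl octalin; 11 2-(trimethylsilyl)ethyl (2E,4Z)-5-iodo-4-methylpenta-2,4-dienoate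
Product: 31 2-(trimethylsilyl)ethyl (2E,4Z,6E)-7-[(1R,2R,4aS,6S,7R,8R,8aS)-2,7-bis[(tert-butyldimethylsilyl)oxy]-3,6,8-trimethyl-1,2,4a,5,6,7,8,8a-octahydronaphthalen-1-yl]-4,6-dimethylhepta-2,4,6-trienoate, via alkenylzirconocene chloride 29 (not isolated), via alkenylzinc chloride 30 (not isolated)
Conditions: Cp2Zr(H)Cl (2 equiv), THF, rt to 40 °C; ZnCl2 (2 equiv), 0 °C; then 11, Pd(PPh3)4 (5 mol %), rt
Reagents that add atoms: none
Why: syn hydrozirconation places zirconium on the less hindered, methyl-bearing alkyne carbon, and transmetalation to zinc followed by Negishi coupling joins the two alkenyl partners with retention, giving the 6E and 4Z alkenes.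

**Step 16**
Reactants: 31 bis-silyl triene ester
Product: 32 2-(trimethylsilyl)ethyl (2E,4Z,6E)-7-[(1R,2R,4aS,6S,7R,8R,8aS)-2,7-dihydroxy-3,6,8-trimethyl-1,2,4a,5,6,7,8,8a-octahydronaphthalen-1-yl]-4,6-dimethylhepta-2,4,6-trienoate
Conditions: HF·pyridine, pyridine, THF, 0 °C to rt
Reagents that add atoms: none
Why: buffered HF cleaves both secondary silyl ethers while the 2-(trimethylsilyl)ethyl ester and the triene survive.

**Step 17**
Reactants: 32 diol
Product: 33 2-(trimethylsilyl)ethyl (2E,4Z,6E)-7-[(1R,4aS,6S,7R,8R,8aS)-7-hydroxy-3,6,8-trimethyl-2-oxo-1,2,4a,5,6,7,8,8a-octahydronaphthalen-1-yl]-4,6-dimethylhepta-2,4,6-trienoate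
Conditions: MnO2 (20 equiv), CH2Cl2, rt
Reagents that add atoms: none
Why: MnO2 oxidises only the allylic C2 alcohol to the enone under neutral conditions, leaving the saturated C7 alcohol and the acidic C1–H alone.

**Step 18**
Reactants: 33 enone; 34 tert-butyldimethyl(prop-2-yn-1-yloxy)silane
Product: 37 2-(trimethylsilyl)ethyl (2E,4Z,6E)-7-[(1R,4aS,6S,7R,8R,8aS)-2-{3-[(tert-butyldimethylsilyl)oxy]prop-1-yn-1-yl}-2,7-dihydroxy-3,6,8-trimethyl-1,2,4a,5,6,7,8,8a-octahydronaphthalen-1-yl]-4,6-dimethylhepta-2,4,6-trienoate, via lithium acetylide 35 (not isolated), via alkynylcerium dichloride 36 (not isolated)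
Conditions: 34 (4 equiv), n-BuLi, THF, −78 °C; CeCl3, −78 °C; then 33, −78 °C; aq. NH4Cl
Reagents that add atoms: none
Why: the weakly basic organocerium acetylide adds 1,2 to the hindered, enolisable enone instead of deprotonating C1, and the new carbinol centre (either epimer) is lost in the next step.

**Step 19**
Reactants: 37 tertiary propargylic alcohol
Product: 38 2-(trimethylsilyl)ethyl (2E,4Z,6E)-7-[(1R,2E,4aS,6S,7R,8R,8aR)-2-{3-[(tert-butyldimethylsilyl)oxy]-2-oxopropylidene}-7-hydroxy-3,6,8-trimethyl-1,2,4a,5,6,7,8,8a-octahydronaphthalen-1-yl]-4,6-dimethylhepta-2,4,6-trienoate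
Conditions: (Ph3P)AuNTf2 (5 mol %), MeOH (1 equiv), toluene, rt
Reagents that add atoms: none
Why: gold-catalysed Meyer–Schuster rearrangement (1,3-hydroxyl shift to the allenol, then tautomerisation) gives the exocyclic enone, and the E isomer is the thermodynamic one because the Z isomer would press the acyl group against the C3 methyl.

**Step 20**
Reactants: 38 protected dienone
Product: 39 (2E,4Z,6E)-7-[(1R,2E,4aS,6S,7R,8R,8aR)-7-hydroxy-2-(3-hydroxy-2-oxopropylidene)-3,6,8-trimethyl-1,2,4a,5,6,7,8,8a-octahydronaphthalen-1-yl]-4,6-dimethylhepta-2,4,6-trienoic acid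
Conditions: TASF [tris(dimethylamino)sulfonium difluorotrimethylsilicate] (4 equiv), DMF, 0 °C to rt; then aq. HCl to pH 4
Reagents that add atoms: none
Why: fluoride cleaves the primary silyl ether and fragments the 2-(trimethylsilyl)ethyl ester (to ethene and Me3SiF) under nearly neutral conditions that spare the dienone and the Z alkene.

**Compound list**
1 | prop-2-yn-1-ol | C#CCO | starting material
2 | dimethyl[(E)-3-(dimethylalumanyloxy)-2-methylprop-1-en-1-yl]alumane (not isolated) | C[Al](C)/C=C(\C)CO[Al](C)C | intermediate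
3 | (E)-3-iodo-2-methylprop-2-en-1-ol | I/C=C(\C)CO | intermediate
4 | (E)-3-iodo-2-methylprop-2-enal | I/C=C(\C)C=O | intermediate
5 | (Z)-[3-(bromomagnesiooxy)-2-methylprop-1-en-1-yl]magnesium bromide (not isolated) | Br[Mg]/C=C(/C)CO[Mg]Br | intermediate
6 | (Z)-3-iodo-2-methylprop-2-en-1-ol | I/C=C(/C)CO | intermediate
7 | (Z)-3-iodo-2-methylprop-2-enal | I/C=C(/C)C=O | intermediate
8 | 2-(trimethylsilyl)ethanol | C[Si](C)(C)CCO | starting material
9 | (triphenylphosphoranylidene)ketene | O=C=C=P(c1ccccc1)(c1ccccc1)c1ccccc1 | starting material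
10 | 2-(trimethylsilyl)ethyl (triphenylphosphoranylidene)acetate (not isolated) | C[Si](C)(C)CCOC(=O)C=P(c1ccccc1)(c1ccccc1)c1ccccc1 | intermediate
11 | 2-(trimethylsilyl)ethyl (2E,4Z)-5-iodo-4-methylpenta-2,4-dienoate | I/C=C(/C)\C=C\C(=O)OCC[Si](C)(C)C | intermediate
12 | methyl (R)-3-hydroxy-2-methylpropanoate (Roche ester) | COC(=O)[C@H](C)CO | starting material
13 | methyl (R)-3-[(tert-butyldimethylsilyl)oxy]-2-methylpropanoate | COC(=O)[C@H](C)CO[Si](C)(C)C(C)(C)C | intermediate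
14 | (R)-3-[(tert-butyldimethylsilyl)oxy]-2-methylpropanal | O=C[C@H](C)CO[Si](C)(C)C(C)(C)C | intermediate
15 | (E)-but-2-en-1-yl(tributyl)stannane (crotyltributylstannane) | C/C=C/C[Sn](CCCC)(CCCC)CCCC | starting material
16 | (2R,3R,4S)-1-[(tert-butyldimethylsilyl)oxy]-2,4-dimethylhex-5-en-3-ol (not isolated) | C=C[C@H](C)[C@@H](O)[C@H](C)CO[Si](C)(C)C(C)(C)C | intermediate
17 | (2R,3R,4S)-2,4-dimethylhex-5-ene-1,3-diol | C=C[C@H](C)[C@@H](O)[C@H](C)CO | intermediate
18 | methyl (triphenylphosphoranylidene)acetate | COC(=O)C=P(c1ccccc1)(c1ccccc1)c1ccccc1 | starting material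
19 | (2S,3R,4S)-3-hydroxy-2,4-dimethylhex-5-enal (not isolated) | C=C[C@H](C)[C@@H](O)[C@H](C)C=O | intermediate
20 | methyl (2E,4R,5R,6S)-5-hydroxy-4,6-dimethylocta-2,7-dienoate | C=C[C@H](C)[C@@H](O)[C@H](C)/C=C/C(=O)OC | intermediate
21 | methyl (2E,4R,5R,6S)-8-(9-borabicyclo[3.3.1]nonan-9-yl)-5-[(9-borabicyclo[3.3.1]nonan-9-yl)oxy]-4,6-dimethyloct-2-enoate (not isolated) | B1(C2CCCC1CCC2)CC[C@H](C)[C@@H](OB1C2CCCC1CCC2)[C@H](C)/C=C/C(=O)OC | intermediate
22 | methyl (2E,4R,5R,6S,9E)-5-hydroxy-4,6,10-trimethyl-11-oxoundeca-2,9-dienoate | O=C/C(C)=C/CC[C@H](C)[C@@H](O)[C@H](C)/C=C/C(=O)OC | intermediate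
23 | methyl (2E,4R,5R,6S,8E,10E)-5,11-bis[(tert-butyldimethylsilyl)oxy]-4,6,10-trimethylundeca-2,8,10-trienoate | CC(C)(C)[Si](C)(C)O/C=C(C)/C=C/C[C@H](C)[C@@H](O[Si](C)(C)C(C)(C)C)[C@H](C)/C=C/C(=O)OC | intermediate
24 | methyl (1S,2R,4aS,6S,7R,8R,8aS)-2,7-bis[(tert-butyldimethylsilyl)oxy]-3,6,8-trimethyl-1,2,4a,5,6,7,8,8a-octahydronaphthalene-1-carboxylate (cis-fused; ester cis to H8a and trans to the C2 silyloxy group) | CC1=C[C@H]2C[C@H](C)[C@@H](O[Si](C)(C)C(C)(C)C)[C@H](C)[C@H]2[C@H](C(=O)OC)[C@H]1O[Si](C)(C)C(C)(C)C | intermediate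
25 | (1S,2R,4aS,6S,7R,8R,8aS)-2,7-bis[(tert-butyldimethylsilyl)oxy]-3,6,8-trimethyl-1,2,4a,5,6,7,8,8a-octahydronaphthalene-1-carbaldehyde | CC1=C[C@H]2C[C@H](C)[C@@H](O[Si](C)(C)C(C)(C)C)[C@H](C)[C@H]2[C@H](C=O)[C@H]1O[Si](C)(C)C(C)(C)C | intermediate
26 | (1R,2R,4aS,6S,7R,8R,8aS)-2,7-bis[(tert-butyldimethylsilyl)oxy]-1-ethynyl-3,6,8-trimethyl-1,2,4a,5,6,7,8,8a-octahydronaphthalene (not isolated) | CC1=C[C@H]2C[C@H](C)[C@@H](O[Si](C)(C)C(C)(C)C)[C@H](C)[C@H]2[C@H](C#C)[C@H]1O[Si](C)(C)C(C)(C)C | intermediate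
27 | lithium acetylide of 26 (not isolated) | CC1=C[C@H]2C[C@H](C)[C@@H](O[Si](C)(C)C(C)(C)C)[C@H](C)[C@H]2[C@H](C#C[Li])[C@H]1O[Si](C)(C)C(C)(C)C | intermediate
28 | (1R,2R,4aS,6S,7R,8R,8aS)-2,7-bis[(tert-butyldimethylsilyl)oxy]-3,6,8-trimethyl-1-(prop-1-yn-1-yl)-1,2,4a,5,6,7,8,8a-octahydronaphthalene | CC1=C[C@H]2C[C@H](C)[C@@H](O[Si](C)(C)C(C)(C)C)[C@H](C)[C@H]2[C@H](C#CC)[C@H]1O[Si](C)(C)C(C)(C)C | intermediate
29 | chlorobis(cyclopentadienyl)[(E)-1-(octalin-1-yl)prop-1-en-2-yl]zirconium, octalin as in 28 (not isolated) | CC1=C[C@H]2C[C@H](C)[C@@H](O[Si](C)(C)C(C)(C)C)[C@H](C)[C@H]2[C@H](/C=C(\C)[Zr](Cl)(C3C=CC=C3)C3C=CC=C3)[C@H]1O[Si](C)(C)C(C)(C)C | intermediate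
30 | chloro[(E)-1-(octalin-1-yl)prop-1-en-2-yl]zinc, octalin as in 28 (not isolated) | CC1=C[C@H]2C[C@H](C)[C@@H](O[Si](C)(C)C(C)(C)C)[C@H](C)[C@H]2[C@H](/C=C(\C)[Zn]Cl)[C@H]1O[Si](C)(C)C(C)(C)C | intermediate
31 | 2-(trimethylsilyl)ethyl (2E,4Z,6E)-7-[(1R,2R,4aS,6S,7R,8R,8aS)-2,7-bis[(tert-butyldimethylsilyl)oxy]-3,6,8-trimethyl-1,2,4a,5,6,7,8,8a-octahydronaphthalen-1-yl]-4,6-dimethylhepta-2,4,6-trienoate | CC1=C[C@H]2C[C@H](C)[C@@H](O[Si](C)(C)C(C)(C)C)[C@H](C)[C@H]2[C@H](/C=C(C)/C=C(C)\C=C\C(=O)OCC[Si](C)(C)C)[C@H]1O[Si](C)(C)C(C)(C)C | intermediate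
32 | 2-(trimethylsilyl)ethyl (2E,4Z,6E)-7-[(1R,2R,4aS,6S,7R,8R,8aS)-2,7-dihydroxy-3,6,8-trimethyl-1,2,4a,5,6,7,8,8a-octahydronaphthalen-1-yl]-4,6-dimethylhepta-2,4,6-trienoate | CC1=C[C@H]2C[C@H](C)[C@@H](O)[C@H](C)[C@H]2[C@H](/C=C(C)/C=C(C)\C=C\C(=O)OCC[Si](C)(C)C)[C@H]1O | intermediate
33 | 2-(trimethylsilyl)ethyl (2E,4Z,6E)-7-[(1R,4aS,6S,7R,8R,8aS)-7-hydroxy-3,6,8-trimethyl-2-oxo-1,2,4a,5,6,7,8,8a-octahydronaphthalen-1-yl]-4,6-dimethylhepta-2,4,6-trienoate | CC1=C[C@H]2C[C@H](C)[C@@H](O)[C@H](C)[C@H]2[C@H](/C=C(C)/C=C(C)\C=C\C(=O)OCC[Si](C)(C)C)C1=O | intermediate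
34 | tert-butyldimethyl(prop-2-yn-1-yloxy)silane | C#CCO[Si](C)(C)C(C)(C)C | starting material
35 | {3-[(tert-butyldimethylsilyl)oxy]prop-1-yn-1-yl}lithium (not isolated) | [Li]C#CCO[Si](C)(C)C(C)(C)C | intermediate
36 | dichloro{3-[(tert-butyldimethylsilyl)oxy]prop-1-yn-1-yl}cerium (not isolated) | Cl[Ce](Cl)C#CCO[Si](C)(C)C(C)(C)C | intermediate
37 | 2-(trimethylsilyl)ethyl (2E,4Z,6E)-7-[(1R,4aS,6S,7R,8R,8aS)-2-{3-[(tert-butyldimethylsilyl)oxy]prop-1-yn-1-yl}-2,7-dihydroxy-3,6,8-trimethyl-1,2,4a,5,6,7,8,8a-octahydronaphthalen-1-yl]-4,6-dimethylhepta-2,4,6-trienoate (C2 configuration not controlled and not needed) | CC1=C[C@H]2C[C@H](C)[C@@H](O)[C@H](C)[C@H]2[C@H](/C=C(C)/C=C(C)\C=C\C(=O)OCC[Si](C)(C)C)C1(O)C#CCO[Si](C)(C)C(C)(C)C | intermediate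
38 | 2-(trimethylsilyl)ethyl (2E,4Z,6E)-7-[(1R,2E,4aS,6S,7R,8R,8aR)-2-{3-[(tert-butyldimethylsilyl)oxy]-2-oxopropylidene}-7-hydroxy-3,6,8-trimethyl-1,2,4a,5,6,7,8,8a-octahydronaphthalen-1-yl]-4,6-dimethylhepta-2,4,6-trienoate | CC1=C[C@H]2C[C@H](C)[C@@H](O)[C@H](C)[C@H]2[C@H](/C=C(C)/C=C(C)\C=C\C(=O)OCC[Si](C)(C)C)/C1=C\C(=O)CO[Si](C)(C)C(C)(C)C | intermediate
39 | (2E,4Z,6E)-7-[(1R,2E,4aS,6S,7R,8R,8aR)-7-hydroxy-2-(3-hydroxy-2-oxopropylidene)-3,6,8-trimethyl-1,2,4a,5,6,7,8,8a-octahydronaphthalen-1-yl]-4,6-dimethylhepta-2,4,6-trienoic acid | CC1=C[C@H]2C[C@H](C)[C@@H](O)[C@H](C)[C@H]2[C@H](/C=C(C)/C=C(C)\C=C\C(=O)O)/C1=C\C(=O)CO | target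

**Step count**
Total: 20 steps. Longest linear sequence: 15 steps (steps 6 to 20, from 12).

**Steps most likely to fail**

Step 12 (intramolecular Diels–Alder). The face of the dienophile is fixed by the equatorial triad, but the endo-ester transition state would give a trans-fused diastereomer of 24; the preference for the exo-ester mode rests only on the steric argument and is not secured by precedent. The fallback sets out from 16, which is isolated by quenching the crotylation of step 8 without methanolic HCl, and comes back at 25. Silylation of the secondary alcohol (TBSOTf, 2,6-lutidine) gives (2R,3R,4S)-1,3-bis[(tert-butyldimethylsilyl)oxy]-2,4-dimethylhex-5-ene F1. HF·pyridine at 0 °C removes only the primary silyl group to give (2R,3R,4S)-3-[(tert-butyldimethylsilyl)oxy]-2,4-dimethylhex-5-en-1-ol F2. Dess–Martin oxidation gives (2S,3R,4S)-3-[(tert-butyldimethylsilyl)oxy]-2,4-dimethylhex-5-enal F3, and a Still–Gennari olefination [(CF3CH2O)2P(O)CH2CO2Me, KN(SiMe3)2, 18-crown-6, THF, −78 °C] gives methyl (2Z,4R,5R,6S)-5-[(tert-butyldimethylsilyl)oxy]-4,6-dimethylocta-2,7-dienoate F4. Hydroboration and Suzuki coupling with 4 as in step 10 give methyl (2Z,4R,5R,6S,9E)-5-[(tert-butyldimethylsilyl)oxy]-4,6,10-trimethyl-11-oxoundeca-2,9-dienoate F5, and TBSOTf/Et3N gives methyl (2Z,4R,5R,6S,8E,10E)-5,11-bis[(tert-butyldimethylsilyl)oxy]-4,6,10-trimethylundeca-2,8,10-trienoate F6. With the Z dienophile the ester and the tether are endo in the same transition state, so the endo rule now works for the cis ring fusion and heating gives the all-cis adduct, methyl (1R,2R,4aS,6S,7R,8R,8aS)-2,7-bis[(tert-butyldimethylsilyl)oxy]-3,6,8-trimethyl-1,2,4a,5,6,7,8,8a-octahydronaphthalene-1-carboxylate F7. i-Bu2AlH at −78 °C gives the (1R,2R,4aS,6S,7R,8R,8aS)-1-carbaldehyde F8, and DBU in CH2Cl2 epimerises C1 to the aldehyde 25, in which the formyl group is trans to both neighbours and free of the clash with the C8 methyl group.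

Step 15 (hydrozirconation/Negishi coupling). The regiochemistry of hydrozirconation next to the crowded C1 centre and the transfer of a hindered trisubstituted alkenyl group are both uncertain. The fallback sets out from 25 and comes back at 31, building the chain by olefination instead of hydrometalation. A Wittig reaction of 25 with 2-(triphenylphosphoranylidene)propanal (toluene, 80 °C) gives (E)-3-[(1R,2R,4aS,6S,7R,8R,8aS)-2,7-bis[(tert-butyldimethylsilyl)oxy]-3,6,8-trimethyl-1,2,4a,5,6,7,8,8a-octahydronaphthalen-1-yl]-2-methylprop-2-enal F9. A Zhao iodo-olefination [Ph3P=C(I)CH3 from ethyltriphenylphosphonium iodide, n-BuLi and I2, then NaN(SiMe3)2, −78 °C] gives the (1E,3Z)-4-iodo-2-methylpenta-1,3-dien-1-yl octalin F10, with iodine cis to the chain. A Heck reaction [Pd(OAc)2, Ag2CO3, DMF, rt] with 2-(trimethylsilyl)ethyl prop-2-enoate F11, made from acryloyl chloride, 8 and Et3N, replaces iodine with retention and gives 31.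

Step 19 (Meyer–Schuster rearrangement). The carbinol of 37 is allylic as well as propargylic and sits in a 1,5-enyne, so gold may divert it into enyne cycloisomerisation, allylic transposition or Rupe dehydration. The fallback sets out from 33, comes back at 38 and replaces steps 18 and 19 by an aldol-type addition and dehydration. Commercial 1-[(tert-butyldimethylsilyl)oxy]propan-2-one is converted [LiN(SiMe3)2, Me3SiCl, −78 °C] into tert-butyldimethyl({2-[(trimethylsilyl)oxy]prop-2-en-1-yl}oxy)silane F12, and NBS gives 1-bromo-3-[(tert-butyldimethylsilyl)oxy]propan-2-one F13. SmI2 (THF, −78 °C) turns F13 into its samarium enolate, which adds to the ketone of 33 in a Reformatsky-type reaction to give the β-hydroxy ketone, 2-(trimethylsilyl)ethyl (2E,4Z,6E)-7-[(1R,4aS,6S,7R,8R,8aS)-2-{3-[(tert-butyldimethylsilyl)oxy]-2-oxopropyl}-2,7-dihydroxy-3,6,8-trimethyl-1,2,4a,5,6,7,8,8a-octahydronaphthalen-1-yl]-4,6-dimethylhepta-2,4,6-trienoate F14. Camphorsulfonic acid (cat., CH2Cl2, rt) dehydrates the tertiary allylic alcohol to the conjugated E dienone 38.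

**Further compounds**
F1 | step 12 | (2R,3R,4S)-1,3-bis[(tert-butyldimethylsilyl)oxy]-2,4-dimethylhex-5-ene | C=C[C@H](C)[C@@H](O[Si](C)(C)C(C)(C)C)[C@H](C)CO[Si](C)(C)C(C)(C)C
F2 | step 12 | (2R,3R,4S)-3-[(tert-butyldimethylsilyl)oxy]-2,4-dimethylhex-5-en-1-ol | C=C[C@H](C)[C@@H](O[Si](C)(C)C(C)(C)C)[C@H](C)CO
F3 | step 12 | (2S,3R,4S)-3-[(tert-butyldimethylsilyl)oxy]-2,4-dimethylhex-5-enal | C=C[C@H](C)[C@@H](O[Si](C)(C)C(C)(C)C)[C@H](C)C=O
F4 | step 12 | methyl (2Z,4R,5R,6S)-5-[(tert-butyldimethylsilyl)oxy]-4,6-dimethylocta-2,7-dienoate | C=C[C@H](C)[C@@H](O[Si](C)(C)C(C)(C)C)[C@H](C)/C=C\C(=O)OC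
F5 | step 12 | methyl (2Z,4R,5R,6S,9E)-5-[(tert-butyldimethylsilyl)oxy]-4,6,10-trimethyl-11-oxoundeca-2,9-dienoate | O=C/C(C)=C/CC[C@H](C)[C@@H](O[Si](C)(C)C(C)(C)C)[C@H](C)/C=C\C(=O)OC
F6 | step 12 | methyl (2Z,4R,5R,6S,8E,10E)-5,11-bis[(tert-butyldimethylsilyl)oxy]-4,6,10-trimethylundeca-2,8,10-trienoate | CC(C)(C)[Si](C)(C)O/C=C(C)/C=C/C[C@H](C)[C@@H](O[Si](C)(C)C(C)(C)C)[C@H](C)/C=C\C(=O)OC
F7 | step 12 | methyl (1R,2R,4aS,6S,7R,8R,8aS)-2,7-bis[(tert-butyldimethylsilyl)oxy]-3,6,8-trimethyl-1,2,4a,5,6,7,8,8a-octahydronaphthalene-1-carboxylate (C1 epimer of 24) | CC1=C[C@H]2C[C@H](C)[C@@H](O[Si](C)(C)C(C)(C)C)[C@H](C)[C@H]2[C@@H](C(=O)OC)[C@H]1O[Si](C)(C)C(C)(C)C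
F8 | step 12 | (1R,2R,4aS,6S,7R,8R,8aS)-2,7-bis[(tert-butyldimethylsilyl)oxy]-3,6,8-trimethyl-1,2,4a,5,6,7,8,8a-octahydronaphthalene-1-carbaldehyde (C1 epimer of 25) | CC1=C[C@H]2C[C@H](C)[C@@H](O[Si](C)(C)C(C)(C)C)[C@H](C)[C@H]2[C@@H](C=O)[C@H]1O[Si](C)(C)C(C)(C)C
F9 | step 15 | (E)-3-[(1R,2R,4aS,6S,7R,8R,8aS)-2,7-bis[(tert-butyldimethylsilyl)oxy]-3,6,8-trimethyl-1,2,4a,5,6,7,8,8a-octahydronaphthalen-1-yl]-2-methylprop-2-enal | CC1=C[C@H]2C[C@H](C)[C@@H](O[Si](C)(C)C(C)(C)C)[C@H](C)[C@H]2[C@H](/C=C(C)/C=O)[C@H]1O[Si](C)(C)C(C)(C)C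
F10 | step 15 | (1R,2R,4aS,6S,7R,8R,8aS)-2,7-bis[(tert-butyldimethylsilyl)oxy]-1-[(1E,3Z)-4-iodo-2-methylpenta-1,3-dien-1-yl]-3,6,8-trimethyl-1,2,4a,5,6,7,8,8a-octahydronaphthalene | CC1=C[C@H]2C[C@H](C)[C@@H](O[Si](C)(C)C(C)(C)C)[C@H](C)[C@H]2[C@H](/C=C(C)/C=C(/C)I)[C@H]1O[Si](C)(C)C(C)(C)C
F11 | step 15 | 2-(trimethylsilyl)ethyl prop-2-enoate | C=CC(=O)OCC[Si](C)(C)C
F12 | step 19 | tert-butyldimethyl({2-[(trimethylsilyl)oxy]prop-2-en-1-yl}oxy)silane | C=C(CO[Si](C)(C)C(C)(C)C)O[Si](C)(C)C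
F13 | step 19 | 1-bromo-3-[(tert-butyldimethylsilyl)oxy]propan-2-one | BrCC(=O)CO[Si](C)(C)C(C)(C)C
F14 | step 19 | 2-(trimethylsilyl)ethyl (2E,4Z,6E)-7-[(1R,4aS,6S,7R,8R,8aS)-2-{3-[(tert-butyldimethylsilyl)oxy]-2-oxopropyl}-2,7-dihydroxy-3,6,8-trimethyl-1,2,4a,5,6,7,8,8a-octahydronaphthalen-1-yl]-4,6-dimethylhepta-2,4,6-trienoate | CC1=C[C@H]2C[C@H](C)[C@@H](O)[C@H](C)[C@H]2[C@H](/C=C(C)/C=C(C)\C=C\C(=O)OCC[Si](C)(C)C)C1(O)CC(=O)CO[Si](C)(C)C(C)(C)C
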